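**Plan**
- Retrosynthetic cuts, in order: C17–O/C16–H and the C15 ketone (enone hydration, allylic oxidation); C13–C16 (ring D); C8–C9 with C13–C14 (ring C and the δ-lactone in one cycloaddition); the C19 and C20 carboxyl reductions; C2–C3 with C4–CH3 (ring A); C5–C10.
- Forward: acyclic β-keto ester → ring A → γ-lactone → acylation of C20–OH → ring C with the δ-lactone → ring D → C11 alcohol, C15 ketone, C17 alcohol.
- Enabling feature: in ring A, C3 is β to C19 (the carboxyl-level carbon on C4 that becomes the lactone OCH2) and C2 is α to C1. With a temporary ketone at C1 (acetoacetate: acyl carbon C1, α-carbon C10, ester C20), ring A closes by 6-endo Michael addition of the C2 enolate to a C3=C4–C19 acrylate.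
- The C4 enolate so formed takes up the C18 methyl in the same flask; the C1 ketone is removed in the next step.
- Stereochemistry: C10 (with C5) from cinchona-amine catalysis; C4 by substrate control, locked by cis-lactone formation; C8/C9 from the tethered cycloaddition under control of C10; C13 by the bridged ring; C11 by axial hydride delivery; C16 by exo-face protonation.

Key step: step 5

Remark on numbering: ent-kaurane numbers are used. Ring A = C1–C5, C10; C18 = methyl and C19 = OCH2 on C4; C6 = γ-lactone carbonyl on C5; C20 = OCH2 on C10; C7 = δ-lactone carbonyl on C8; ring C = C8, C9, C11–C14; ring D = C8, C13–C16; C17 = CH2OH on C16. α is the ring A face carrying C19, C6 and C20; β is the opposite face (C18, H5, C9).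
Assumption: the sense of induction of the hydroquinidine-derived catalyst in step 4 is taken by analogy with related allylic alkylations; the hydroquinine-derived pseudo-enantiomer would be used if it proves opposite.

Step 1
Reactants: 1 allyl acetoacetate; 2 allyl bromide
Product: 3 prop-2-enyl 2-acetylpent-4-enoate (racemic)
Conditions: K2CO3, acetone, 56 °C
Reagents that add atoms: none
Why: Standard SN2 C-alkylation of the β-keto ester enolate gives the mono-allylated acetoacetate, which supplies C2, C1, C10, C20 and the C9/C11/C12 arm; C10 is still enolisable, so no stereocentre is fixed.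

Step 2
Reactants: 4 tert-butyl acrylate; 5 ethyl glyoxylate
Product: 6 4-tert-butyl 1-ethyl 2-hydroxy-3-methylidenebutanedioate (racemic)
Conditions: DABCO (20 mol%), dioxane, 25 °C
Reagents that add atoms: none
Why: Morita–Baylis–Hillman reaction of the acrylate with the highly electrophilic glyoxylate aldehyde gives the allylic alcohol that carries C3, C4, C19 (acrylate) and C5, C6 (glyoxylate).

Step 3
Reactants: 6 allylic alcohol
Product: 7 4-tert-butyl 1-ethyl 2-(tert-butoxycarbonyloxy)-3-methylidenebutanedioate (racemic)
Conditions: Boc2O, DMAP (cat.), CH2Cl2, 0 → 25 °C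
Reagents that add atoms: di-tert-butyl dicarbonate, CC(C)(C)OC(=O)OC(=O)OC(C)(C)C
Why: DMAP-catalysed O-acylation gives the allylic tert-butyl carbonate, the usual activated form of such adducts for Lewis-base-catalysed allylic substitution.

Step 4
Reactants: 3 allyl 2-acetylpent-4-enoate; 7 allylic carbonate
Product: 8 2-tert-butyl 3-ethyl 4-prop-2-enyl (3R,4R)-4-acetylhepta-1,6-diene-2,3,4-tricarboxylate (chain C4 = C10 and chain C3 = C5 of the target)
Conditions: (DHQD)2AQN (10 mol%), toluene, 25 °C
Reagents that add atoms: none
Why: Lewis-base-catalysed asymmetric allylic alkylation (SN2′ attack of the quinuclidine nitrogen at C3 with loss of CO2 and tert-butoxide, deprotonation of 3, then SN2′ attack of the enolate at C5 inside the chiral ammonium ion pair) forms C5–C10 and should set the C10 quaternary centre and C5 under catalyst control, the C5 epimer being removable by chromatography.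

Step 5
Reactants: 8 acyclic keto triester
Product: 11 ring A keto triester (C1 ketone; C4 bears β-methyl and α-CO2tBu; C5 bears α-CO2Et; C10 bears α-CO2-allyl and β-allyl), via ketone lithium enolate 9 (not isolated), via cyclised ester lithium enolate 10 (not isolated)
Conditions: LiN(SiMe3)2 (1.05 equiv), THF, −78 → −40 °C; then MeI, DMPU, −40 → 0 °C
Reagents that add atoms: iodomethane, CI
Why: LiN(SiMe3)2 at −78 °C removes a proton from the unhindered C2 methyl of the ketone (the doubly activated C5–H is shielded by the C10 quaternary centre), and on warming the C2 enolate adds to C3, the β-carbon of the C3=C4–C19 acrylate, which closes ring A and leaves the tert-butyl ester enolate at C4 that MeI then C-alkylates. The closest known reaction type is the Michael-initiated ring closure with in situ enolate alkylation (tandem conjugate addition–alkylation), here intramolecular as in the second stage of a Robinson-type or double Michael annulation. Ring A closes in the stereoelectronically allowed 6-endo-trig mode (enol-endo with respect to the nucleophile), which places the new enolate carbon C4 inside the ring. The only new stereocentre, C4, is set in the alkylation: MeI should approach the exocyclic enolate on the β face, anti to the vicinal C5 ester and to the 1,3-related C10 ester, so that C19 ends cis to C6 and C20 as the later lactone needs. The step needs site selectivity for C2 over C5 in the deprotonation, C- over O-addition, and alkylation of C4 before the enolate equilibrates to the more acidic C2 position; the bulky amide base at low temperature, the reversibility of O-addition and fast trapping by excess MeI/DMPU are counted on for these.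

Step 6
Reactants: 11 ring A keto triester
Product: 13 ring A triester with C1 as CH2 (C4 C5 C10 substituents as in 11), via tosylhydrazone 12 (not isolated)
Conditions: TsNHNH2, EtOH, 70 °C; then catecholborane, CHCl3, 0 °C; then NaOAc·3H2O, 60 °C
Reagents that add atoms: none
Why: Tosylhydrazone formation at the only ketone, hydride reduction of C=N by catecholborane and acetate-induced loss of sulfinate and N2 (tosylhydrazone deoxygenation) remove the temporary C1 carbonyl without touching the esters or alkenes.

Step 7
Reactants: 13 ring A triester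
Product: 14 C19 carboxylic acid (tert-butyl ester cleaved; ethyl and allyl esters kept)
Conditions: CF3CO2H, CH2Cl2, 0 → 25 °C
Reagents that add atoms: none
Why: Acidolysis cleaves only the tert-butyl ester (lost as 2-methylpropene), which unmasks the C19 acid selectively.

Step 8
Reactants: 14 C19 acid
Product: 17 γ-lactone allyl ester (C19H2–O–C6(=O) lactone cis-fused to ring A; C10 bears α-CO2-allyl and β-allyl), via acid chloride 15 (not isolated), via hydroxy diester 16 (not isolated)
Conditions: (COCl)2, DMF (cat.), CH2Cl2, 0 °C; then NaBH4, THF/DMF, −20 → 0 °C; then TsOH (cat.), CH2Cl2, 25 °C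
Reagents that add atoms: none
Why: NaBH4 reduces the acid chloride far faster than the esters, and the resulting C19 alcohol closes the five-membered lactone on the cis C6 ethyl ester (faster than the six-membered alternative on the hindered C20 ester), which brings C19 to the OCH2 level and locks the C4/C5 cis relationship.

Step 9
Reactants: 17 γ-lactone allyl ester
Product: 18 γ-lactone C20 carboxylic acid
Conditions: Pd(PPh3)4 (5 mol%), morpholine, THF, 25 °C
Reagents that add atoms: none
Why: Tsuji–Trost deallylation: zerovalent palladium ionises the allyl ester to a π-allyl complex that morpholine intercepts, freeing the C20 acid and leaving the lactone and the C-allyl group untouched.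

Step 10
Reactants: 18 C20 acid
Product: 20 γ-lactone C20 primary alcohol (C10 bears α-CH2OH and β-allyl), via acid chloride 19 (not isolated)
Conditions: (COCl)2, DMF (cat.), CH2Cl2, 0 °C; then NaBH4, THF/DMF, −40 → −20 °C
Reagents that add atoms: none
Why: Chemoselective hydride reduction of the acid chloride at low temperature (the hindered γ-lactone is not reduced) gives the neopentylic C20 alcohol, which is carried on at once because base could shift the lactone from O19 to O20.

Step 11
Reactants: 21 diethyl malonate; 22 2,3-dibromopropene
Product: 23 diethyl 2-(2-bromoprop-2-enyl)propanedioate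
Conditions: NaH, THF, 0 → 25 °C
Reagents that add atoms: none
Why: Malonic ester alkylation takes place by SN2 at the allylic CH2Br only, the vinylic bromide being inert.

Step 12
Reactants: 23 alkylated malonate
Product: 24 2-(2-bromoprop-2-enyl)propanedioic acid
Conditions: KOH, EtOH/H2O, 60 °C; then HCl (aq.)
Reagents that add atoms: potassium hydroxide, [K+].[OH-]
Why: Ordinary saponification of both ethyl esters gives the malonic acid needed for the methylenation.

Step 13
Reactants: 24 substituted malonic acid
Product: 25 4-bromo-2-methylidenepent-4-enoic acid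
Conditions: Et2NH, (CH2O)n, EtOAc, 77 °C
Reagents that add atoms: formaldehyde, C=O
Why: Mannich condensation of the malonic acid with formaldehyde and the amine followed by decarboxylative elimination of the amine is the standard route to 2-substituted acrylic acids; C7, C8 and C14–C17 are now in place.

Step 14
Reactants: 20 C20 alcohol; 25 acrylic acid
Product: 26 C20 ester of 20 with 25 (C20–O–C7(=O)–C8(=C14H2)–C15H2–C16(Br)=C17H2)
Conditions: EDCI, DMAP (cat.), CH2Cl2, 0 → 25 °C
Reagents that add atoms: none
Why: Carbodiimide/DMAP esterification acylates the primary alcohol under near-neutral conditions and installs the dienophile on the tether that will become the δ-lactone.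

Step 15
Reactants: 26 allyl ester-tethered acrylate
Product: 27 methyl ketone (C9H2–C11(=O)–C12H3 arm on C10)
Conditions: PdCl2 (10 mol%), CuCl, O2 (1 atm), DMF/H2O, 25 °C
Reagents that add atoms: water, O
Why: Wacker oxidation is Markovnikov-selective for the monosubstituted C11=C12 alkene, while the two 1,1-disubstituted alkenes (acrylate and bromoalkene) do not react, so the C11 oxygen enters here.

Step 16
Reactants: 27 methyl ketone
Product: 28 (E)-enaminone (C11(=O)–C12H=C13H–NMe2 arm on C10)
Conditions: Me2NCH(OMe)2, toluene, 90 °C
Reagents that add atoms: N,N-dimethylformamide dimethyl acetal, COC(OC)N(C)C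
Why: Formamide acetal condensation occurs at the unhindered C12 methyl and not at the neopentylic C9 methylene, giving the vinylogous amide that supplies C13.

Step 17
Reactants: 28 enaminone
Product: 31 tricyclic enone (ring A/γ-lactone spiro-linked at C10 to the cis-fused δ-lactone/cyclohexenone; C11 ketone; C12=C13; C8 bears the 2-bromoallyl group), via amino silyloxy diene 29 (not isolated), via cycloadduct 30 (not isolated)
Conditions: TBSOTf, Et3N, CH2Cl2, 0 °C; then toluene, 80 °C; then HF (aq.), MeCN, 0 °C
Reagents that add atoms: none
Why: Soft enolisation toward C9 gives a 1-amino-3-silyloxy diene whose ester-tethered intramolecular Diels–Alder reaction with the 2-substituted acrylate forms C8–C9 and C13–C14 through the endo transition state, with ring C expected to grow on the face of the nascent δ-lactone away from C5; this would give the cis-fused lactone with C8 and C9 as in the target, after which HF hydrolyses the silyl enol ether and eliminates dimethylamine to the enone.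

Step 18
Reactants: 31 tricyclic enone
Product: 32 16-methylidene-11-ketone with the bicyclo[3.2.1]octane closed (C15 is CH2)
Conditions: Bu3SnH, AIBN (cat.), benzene, 80 °C, slow addition
Reagents that add atoms: none
Why: Tin-mediated radical cyclisation: the C16 vinyl radical adds 5-exo-trig to C13, the β-carbon of the enone, necessarily on the face that carries the C8 side chain, which closes ring D and fixes C13; the α-keto radical is then reduced by the stannane.

Step 19
Reactants: 32 11-ketone
Product: 33 11-alcohol (equatorial OH cis to the C9–C10 bond and trans to H9)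
Conditions: NaBH4, MeOH/THF, −20 °C
Reagents that add atoms: none
Why: The small hydride should attack the C11 ketone axially, anti to the axial C9–C10 bond on the adjacent carbon, giving the equatorial and thermodynamically preferred alcohol while both lactones survive at low temperature.

Step 20
Reactants: 33 11-alcohol
Product: 34 11,15-diol (allylic C15 alcohol; C15 configuration not controlled)
Conditions: SeO2 (0.5 equiv), t-BuOOH, CH2Cl2, 25 °C
Reagents that add atoms: tert-butyl hydroperoxide, CC(C)(C)OO
Why: Selenium dioxide allylic hydroxylation (ene reaction then [2,3]-shift) occurs at C15, the only non-bridgehead allylic position of the exocyclic alkene, a reaction well known for 16-methylidene bicyclo[3.2.1]octanes of this family.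

Step 21
Reactants: 34 11,15-diol
Product: 35 16-methylidene-15-ketone (11-OH free)
Conditions: MnO2, CH2Cl2, 25 °C
Reagents that add atoms: none
Why: Activated MnO2 oxidises only the allylic C15 alcohol, giving the exocyclic enone and leaving the saturated C11 alcohol.

Step 22
Reactants: 35 exocyclic enone
Product: 37 target CNP0555433.1, via C17 pinacol boronate 36 (not isolated)
Conditions: B2pin2, CuCl (5 mol%), Xantphos (5 mol%), NaOtBu (10 mol%), MeOH, THF, 25 °C; then H2O2 (30% aq.), pH 7 phosphate buffer, 0 °C
Reagents that add atoms: hydrogen peroxide, OO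
Why: Copper-catalysed conjugate borylation puts boron on C17, and methanol protonates the enolate on the open exo face of ring D so that the CH2B group is endo as required; buffered peroxide oxidation of C–B with retention then gives the primary alcohol without epimerising C16.

**Compound list**
1 | prop-2-enyl 3-oxobutanoate (allyl acetoacetate) | CC(=O)CC(=O)OCC=C | starting material
2 | 3-bromoprop-1-ene (allyl bromide) | C=CCBr | starting material
3 | prop-2-enyl 2-acetylpent-4-enoate (racemic) | CC(=O)C(CC=C)C(=O)OCC=C | intermediate
4 | tert-butyl acrylate | C=CC(=O)OC(C)(C)C | starting material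
5 | ethyl glyoxylate | CCOC(=O)C=O | starting material
6 | 4-tert-butyl 1-ethyl 2-hydroxy-3-methylidenebutanedioate (racemic) | CCOC(=O)C(O)C(=C)C(=O)OC(C)(C)C | intermediate
7 | 4-tert-butyl 1-ethyl 2-(tert-butoxycarbonyloxy)-3-methylidenebutanedioate (racemic) | CCOC(=O)C(OC(=O)OC(C)(C)C)C(=C)C(=O)OC(C)(C)C | intermediate
8 | 2-tert-butyl 3-ethyl 4-prop-2-enyl (3R,4R)-4-acetylhepta-1,6-diene-2,3,4-tricarboxylate | CC(=O)[C@](CC=C)(C(=O)OCC=C)[C@@H](C(=C)C(=O)OC(C)(C)C)C(=O)OCC | intermediate
9 | lithium enolate of the C1 ketone of 8 (C1=C2 enolate) | C=C(O[Li])[C@](CC=C)(C(=O)OCC=C)[C@@H](C(=C)C(=O)OC(C)(C)C)C(=O)OCC | intermediate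
10 | ring A ketone with the lithium tert-butyl ester enolate at C4 | O=C1CCC(=C(O[Li])OC(C)(C)C)[C@@H](C(=O)OCC)[C@@]1(CC=C)C(=O)OCC=C | intermediate
11 | ring A keto triester: C1 ketone; C4 β-methyl, α-CO2tBu; C5 α-CO2Et; C10 α-CO2-allyl, β-allyl | O=C1CC[C@@](C)(C(=O)OC(C)(C)C)[C@@H](C(=O)OCC)[C@@]1(CC=C)C(=O)OCC=C | intermediate
12 | C1 tosylhydrazone of 11 | Cc1ccc(cc1)S(=O)(=O)NN=C1CC[C@@](C)(C(=O)OC(C)(C)C)[C@@H](C(=O)OCC)[C@@]1(CC=C)C(=O)OCC=C | intermediate
13 | ring A triester with C1 as CH2, substituents as in 11 | C1CC[C@@](C)(C(=O)OC(C)(C)C)[C@@H](C(=O)OCC)[C@@]1(CC=C)C(=O)OCC=C | intermediate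
14 | C19 carboxylic acid of 13 | C1CC[C@@](C)(C(=O)O)[C@@H](C(=O)OCC)[C@@]1(CC=C)C(=O)OCC=C | intermediate
15 | C19 acid chloride of 14 | C1CC[C@@](C)(C(=O)Cl)[C@@H](C(=O)OCC)[C@@]1(CC=C)C(=O)OCC=C | intermediate
16 | C19 primary alcohol with C6 ethyl ester and C20 allyl ester | C1CC[C@@](C)(CO)[C@@H](C(=O)OCC)[C@@]1(CC=C)C(=O)OCC=C | intermediate
17 | cis-fused γ-lactone (C19H2–O–C6=O) with C10 α-CO2-allyl, β-allyl | C[C@@]12CCC[C@](CC=C)(C(=O)OCC=C)[C@@H]1C(=O)OC2 | intermediate
18 | γ-lactone C20 carboxylic acid | C[C@@]12CCC[C@](CC=C)(C(=O)O)[C@@H]1C(=O)OC2 | intermediate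
19 | γ-lactone C20 acid chloride | C[C@@]12CCC[C@](CC=C)(C(=O)Cl)[C@@H]1C(=O)OC2 | intermediate
20 | γ-lactone C20 primary alcohol (C10 α-CH2OH, β-allyl) | C[C@@]12CCC[C@](CC=C)(CO)[C@@H]1C(=O)OC2 | intermediate
21 | diethyl malonate | CCOC(=O)CC(=O)OCC | starting material
22 | 2,3-dibromopropene | C=C(Br)CBr | starting material
23 | diethyl 2-(2-bromoprop-2-enyl)propanedioate | CCOC(=O)C(CC(Br)=C)C(=O)OCC | intermediate
24 | 2-(2-bromoprop-2-enyl)propanedioic acid | OC(=O)C(CC(Br)=C)C(=O)O | intermediate
25 | 4-bromo-2-methylidenepent-4-enoic acid | C=C(Br)CC(=C)C(=O)O | intermediate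
26 | C20 ester of 20 with 25 | C[C@@]12CCC[C@](CC=C)(COC(=O)C(=C)CC(Br)=C)[C@@H]1C(=O)OC2 | intermediate
27 | methyl ketone (2-oxopropyl arm on C10) | C[C@@]12CCC[C@](CC(C)=O)(COC(=O)C(=C)CC(Br)=C)[C@@H]1C(=O)OC2 | intermediate
28 | (E)-enaminone (4-dimethylamino-2-oxobut-3-enyl arm on C10) | C[C@@]12CCC[C@](CC(=O)/C=C/N(C)C)(COC(=O)C(=C)CC(Br)=C)[C@@H]1C(=O)OC2 | intermediate
29 | 1-dimethylamino-3-(tert-butyldimethylsilyloxy) diene C9=C11–C12=C13 on C10 | C[C@@]12CCC[C@](/C=C(\O[Si](C)(C)C(C)(C)C)/C=C/N(C)C)(COC(=O)C(=C)CC(Br)=C)[C@@H]1C(=O)OC2 | intermediate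
30 | Diels–Alder adduct: cis-fused δ-lactone/cyclohexene with C11 silyl enol ether and C13 NMe2 (C13 configuration open) | C[C@@]12CCC[C@]3(COC(=O)[C@@]4(CC(Br)=C)CC(N(C)C)C=C(O[Si](C)(C)C(C)(C)C)[C@H]43)[C@@H]1C(=O)OC2 | intermediate
31 | tricyclic enone: C11 ketone, C12=C13, C8 2-bromoallyl, C8/C9 as in the target | C[C@@]12CCC[C@]3(COC(=O)[C@@]4(CC(Br)=C)CC=CC(=O)[C@H]43)[C@@H]1C(=O)OC2 | intermediate
32 | 16-methylidene-11-ketone with rings C and D closed (C15 = CH2) | C[C@@]12CCC[C@]3(COC(=O)[C@@]45C[C@@H](CC(=O)[C@H]43)C(=C)C5)[C@@H]1C(=O)OC2 | intermediate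
33 | 11-alcohol, 16-methylidene (C11 as in the target) | C[C@@]12CCC[C@]3(COC(=O)[C@@]45C[C@@H](C[C@@H](O)[C@H]43)C(=C)C5)[C@@H]1C(=O)OC2 | intermediate
34 | 11,15-diol, 16-methylidene (C15 configuration open) | C[C@@]12CCC[C@]3(COC(=O)[C@@]45C[C@@H](C[C@@H](O)[C@H]43)C(=C)C5O)[C@@H]1C(=O)OC2 | intermediate
35 | 11-hydroxy-16-methylidene-15-ketone | C[C@@]12CCC[C@]3(COC(=O)[C@@]45C[C@@H](C[C@@H](O)[C@H]43)C(=C)C5=O)[C@@H]1C(=O)OC2 | intermediate
36 | C17 pinacol boronate of the 15-ketone (C16 as in the target) | C[C@@]12CCC[C@]3(COC(=O)[C@@]45C[C@@H](C[C@@H](O)[C@H]43)[C@@H](CB6OC(C)(C)C(C)(C)O6)C5=O)[C@@H]1C(=O)OC2 | intermediate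
37 | CNP0555433.1 | C[C@@]12CCC[C@]3(COC(=O)[C@@]45C[C@@H](C[C@@H](O)[C@H]43)[C@@H](CO)C5=O)[C@@H]1C(=O)OC2 | target

**Step count and risks**
Total steps: 22. Longest linear sequence: 18 steps (steps 2–10, then 14–22, from 4 and 5).

Steps most likely to fail:

Step 4 – poor control of the C10 quaternary centre (low enantio- or diastereofacial selectivity, or low reactivity of the hindered α-substituted β-keto ester toward the ammonium intermediate). The fallback sets out from 1 and 7 and comes back at 8. Compound 1 is first alkylated with 7 under achiral DABCO catalysis to the tertiary β-keto ester prop-2-enyl 2-acetyl-3-(ethoxycarbonyl)-4-(tert-butoxycarbonyl)pent-4-enoate F1. The quaternary centre is then made by asymmetric phase-transfer C-allylation of F1 with 2 (chiral binaphthyl-derived spiro ammonium bromide, K2CO3, toluene, 0 °C). Here the ion-paired enolate, not the electrophile, carries the stereochemical information; the C5 epimer of 8 would be separated and recycled by base epimerisation.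

Step 5 – proton transfer from C2 to the C4 ester enolate before alkylation (methylation at C2 or on oxygen), or deprotonation at C5 with migration of the C3=C4 alkene into conjugation. The fallback sets out from 8 and comes back at 13; it separates ring closure from methylation. TMSOTf/Et3N converts the methyl ketone of 8 into the trimethylsilyl enol ether F2. F2 closes ring A by Lewis acid-catalysed Mukaiyama–Michael addition (TiCl4 or cat. HNTf2, CH2Cl2, −78 °C) to the ring A keto triester lacking the C4 methyl F3. F3 is deoxygenated as in step 6 through its tosylhydrazone F4 to the ring A triester with C1 as CH2 and C4–H F5. F5 has no ketone left; it is deprotonated with LiN(iPr)2 at the less hindered C4–H and methylated with MeI anti to the C5 ester to give 13.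

Step 17 – failure of the soft enolisation of the vinylogous amide, or poor endo/facial selectivity at the temperature the tethered cycloaddition needs. The fallback sets out from 28 and comes back at 31. The amino group of 28 is exchanged for methoxy (MeOH, TsOH cat.) to give the (E)-β-methoxy enone F6. TBSOTf/Et3N converts F6 into the 1-methoxy-3-silyloxy diene F7, a diene class for which soft enolisation is routine. Its cycloaddition can be run at low temperature with Me2AlCl bound to the acrylate carbonyl, giving the methoxy cycloadduct silyl enol ether F8. CF3CO2H then eliminates methanol and cleaves the silyl enol ether to 31.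

**Further compounds**
F1 | step 4 | prop-2-enyl 2-acetyl-3-(ethoxycarbonyl)-4-(tert-butoxycarbonyl)pent-4-enoate (stereoisomer mixture) | CC(=O)C(C(=O)OCC=C)C(C(=C)C(=O)OC(C)(C)C)C(=O)OCC
F2 | step 5 | trimethylsilyl enol ether of the C1 ketone of 8 | C=C(O[Si](C)(C)C)[C@](CC=C)(C(=O)OCC=C)[C@@H](C(=C)C(=O)OC(C)(C)C)C(=O)OCC
F3 | step 5 | ring A keto triester lacking the C4 methyl (C4–H, configuration open) | O=C1CCC(C(=O)OC(C)(C)C)[C@@H](C(=O)OCC)[C@@]1(CC=C)C(=O)OCC=C
F4 | step 5 | C1 tosylhydrazone of F3 | Cc1ccc(cc1)S(=O)(=O)NN=C1CCC(C(=O)OC(C)(C)C)[C@@H](C(=O)OCC)[C@@]1(CC=C)C(=O)OCC=C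
F5 | step 5 | ring A triester with C1 as CH2 and C4–H | C1CCC(C(=O)OC(C)(C)C)[C@@H](C(=O)OCC)[C@@]1(CC=C)C(=O)OCC=C
F6 | step 17 | (E)-β-methoxy enone (4-methoxy-2-oxobut-3-enyl arm on C10) | C[C@@]12CCC[C@](CC(=O)/C=C/OC)(COC(=O)C(=C)CC(Br)=C)[C@@H]1C(=O)OC2
F7 | step 17 | 1-methoxy-3-(tert-butyldimethylsilyloxy) diene on C10 | C[C@@]12CCC[C@](/C=C(\O[Si](C)(C)C(C)(C)C)/C=C/OC)(COC(=O)C(=C)CC(Br)=C)[C@@H]1C(=O)OC2
F8 | step 17 | methoxy cycloadduct with C11 silyl enol ether (C13 configuration open) | C[C@@]12CCC[C@]3(COC(=O)[C@@]4(CC(Br)=C)CC(OC)C=C(O[Si](C)(C)C(C)(C)C)[C@H]43)[C@@H]1C(=O)OC2
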